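| setting | epsilon | beta | flask |
|---|---|---|---|
| left-handed substrate | 5.0 × 10⁻⁴ M | 7.5 × 10⁻⁴ M | 5.0 × 10⁻⁴ M |
| right-handed substrate | 5.0 × 10⁻⁴ M | 7.5 × 10⁻⁴ M | 5.0 × 10⁻⁴ M |
| gas | 0.22 mM (held) | 0.22 mM (held) | 0.22 mM (held) |
| free catalyst | 0.2 mol% | 0.2 mol% | 0.2 mol% |
| remark | the very flask that is asked about, followed so far | run made earlier |  |
| time |  |  | 6.0 min |

epsilon run (percent of the left-handed substrate and right-handed substrate together charged)

| time / s | right-handed substrate / % | left-handed substrate / % | left-handed product / % |
|---|---|---|---|
| 10.0 | 49.1 | 48.3 | 0.8 |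
| 15.0 | 49.1 | 48.1 | 2.1 |
| 25.0 | 47.6 | 46.1 | 3.7 |
| 40.0 | 47.4 | 43.8 | 5.9 |
| 60.0 | 45.8 | 41.6 | 8.6 |
| 120 | 41.7 | 34.7 | 16.0 |

beta run (percent of the left-handed substrate and right-handed substrate together charged)

| time / min | right-handed substrate / % | left-handed substrate / % | left-handed product / % |
|---|---|---|---|
| 0.333 | 48.9 | 46.1 | 3.9 |
| 0.500 | 47.3 | 44.4 | 5.3 |
| 1.00 | 44.8 | 40.0 | 10.5 |
| 1.50 | 42.6 | 35.8 | 14.6 |
| 2.50 | 38.3 | 28.0 | 22.4 |
| 4.00 | 32.4 | 19.3 | 30.5 |

(each reading ± 0.3 percentage points)

- free catalyst is single-handed; left-handed substrate and right-handed substrate are mirror images of each other, charged as a racemate, each of them at the stated concentration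
- the analysis behind the earlier runs scatters by 0.3 percentage points, standard deviation
- at the start none of the gas is in solution

* whether the excess of right-handed substrate over left-handed substrate among what is left of the two reaches 80 % by 6.0 min (no / yes)
* the highest excess of right-handed substrate over left-handed substrate among what is left of the two up to 6.0 min

From the earliest readings the two substrates drew apart, so I followed ln([right-handed substrate]/[left-handed substrate]) and replaced its curve by its mean slope. This is the splitting rate, 0.0919 min⁻¹ in epsilon, the difference of the two pseudo-first-order constants. The excess is this ratio minus one, over the ratio plus one. Beta's slope was 0.125 min⁻¹ up to 2.50 min and 0.130 min⁻¹ up to 4.00 min, so the mean hid no slowing there.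

Beta's rate was larger than epsilon's, but beta held 1.50 times epsilon's catalyst and the same multiple of each substrate, so two settings differed. I assumed that the substrate amounts leave the splitting rate unchanged and that it falls with the catalyst, but not faster than in proportion. On that assumption beta's rate was a ceiling for epsilon, giving 37.0 % at 6.0 min, and that rate scaled down gave a floor of 25.3 %. Epsilon's last readings, each pushed 2 standard deviations apart, lowered the ceiling to 31.2 %. Unpushed, they gave my figure of 26.9 %, far below 80 %.

The forecast, no and 27 %, held that the excess “rises steadily”, and its figure lay inside my bracket. The flask gave no and 29.7 %, also inside, a mean splitting rate of 0.102 min⁻¹.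

    partner + free catalyst + left-handed substrate → free catalyst + left-handed product (k = 7.20 × 10⁷ L² mol⁻² s⁻¹)
    partner + free catalyst + right-handed substrate → free catalyst + right-handed product (k = 3.30 × 10⁷ L² mol⁻² s⁻¹)
    free catalyst → spent catalyst (k = 3.70 × 10⁻⁶ s⁻¹)
    2 free catalyst ⇌ resting dimer, settled at all times (K = 1.00 × 10⁷ L mol⁻¹)
    gas ⇌ partner, rate k5*(csat - [partner]) (kL = 1.30 s⁻¹)

Just after the start, the left-handed step used partner 2.2 times as fast as the right-handed step. At 6.00 min, partner stood at 2.19 × 10⁻⁴ M and was made 1.00 times as fast as it was used. In the neighbouring flask with 0.8 mol% of free catalyst, 10.6 % of the catalyst stood free at 6.00 min against 20.0 % in the asked flask, so free catalyst at that time was 2.11 times as concentrated. My splitting rate scaled by that gives 52.5 %, and the computed top was 56.9 %.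

(The readings were computed on assumed constants; scatter was added.)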